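## Structural features

The target is a carbon–carbon linked dimer of two isoliquiritigenin-type chalcones: four benzene rings (A to D) joined by two (E)-enone bridges, with no sp3 carbon. Ring A (2,4-dihydroxyphenyl) is the aryl ketone of enone 1, whose β-carbon sits on B1 of ring B. Ring B carries OH at B4 and is bonded through B3 to C5 of ring C. Ring C bears the ketone of enone 2 at C1, OH at C2 and C4, and H at C3 and C6; enone 2 ends in ring D (4-hydroxyphenyl). There is no stereocentre, so no stereocentres stand next to each other; the only stereochemical elements are the two E double bonds. The fragile groups are the two 2-hydroxyaryl enones, which are Michael acceptors, close to flavanones under acid or base and isomerise in light, and the six free phenols, which oxidise easily in base. The real difficulty is the unsymmetrical biaryl bond B3–C5, flanked by an oxygen on each ring, together with building two similar enones once each and in the right orientation. The key step exploits ring C: C2–C3–C4–C5 has the oxidation pattern of a 4-aryl-3-oxobutanoate (C2 ester carbon, C4 ketone carbon, C5 the benzylic carbon already bonded to ring B), and C6–C1 is a terminal ynone (C6–H, C1 acylated).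

## Logic of the disconnections

19 to 18. The six phenolic O–H bonds are traced back to O–CH3 ethers. Methyl is the only group that survives every earlier step (strong amide base, silylation, heating with palladium and amine) and it comes with the commercial building blocks. The forward step must cleave six aryl methyl ethers without damaging two enones.

18 to 13 and 17. The bond between B1 and the β-carbon of enone 1 is cut. This removes ring A and a whole enone in one stroke and leaves a simple aryl bromide on ring B. The forward Heck reaction must attack only the terminal alkene of 17 and not the internal enone already present in 13.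

17 to 16, and 16 to 14 and 15. The vinyl ketone 17 polymerises easily, so it is traced to the storable β-chloro ketone 16, which releases 17 in the Heck flask. 16 is cut at the bond between ring A and its carbonyl carbon, giving 14 and 15. The forward acylation must go para to one methoxy group and ortho to the other.

13 to 12. The O–CH3 bonds at C2 and C4 of ring C are removed. Capping these two phenols before the Heck step blocks phenoxide addition to 17 and flavanone-type closure. The forward step must alkylate a hydrogen-bonded phenol next to the ketone.

12 to 6 and 9. Ring C is opened at C1–C2 and C5–C6. This is the strategic cut: it gives an acyclic diene that already holds ring B, and an ynone that already holds ring D and the E alkene of enone 2. The biaryl bond therefore never has to be made by coupling. The forward step needs one regiochemistry and must use the alkyne, not the styryl alkene, of 9.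

6 to 5 to 4. The two O–Si bonds are removed one after the other, leading to the β-keto ester 4. The forward steps need regioselective enolisation (first towards C2, then at the benzylic C4) and strict exclusion of water.

4 to 1 and 2. The bond between the ketone carbon and the α-methylene of the ester is cut, giving an arylacetic acid and a malonate equivalent. The forward step is a C-acylation followed by alcoholysis and decarboxylation.

9 to 8 to 7. The ketone is traced to the secondary alcohol 8, and the bond between the carbinol carbon and the alkyne is cut, leading to the enal 7 and an ethynyl anion equivalent. The forward steps need 1,2-addition and a neutral oxidation that spares the terminal alkyne.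

## Other disconnections considered

Alternative 1: The cut runs through ring B at B2–B3 and B4–B5. B5, B6, B1 and B2 come from methyl coumalate A2, and B3–B4 from the enol ether bond of tert-butyl[(6-methoxy-1-benzofuran-2-yl)oxy]dimethylsilane A3, whose benzo ring is ring C. In the forward sense the electron-rich C2=C3 bond of A3 would add across C3 and C6 of A2 with inverse electron demand. The bridged lactone would then undergo decarboxylative cycloreversion, and β-elimination of the ring C phenoxide from B4 would aromatise ring B to give methyl 4-(tert-butyldimethylsilyloxy)-3-(2-hydroxy-4-methoxyphenyl)benzoate A1.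
- In favour: it forms the doubly oxygen-flanked biaryl bond without a cross-coupling, which is equal to the chosen plan. Its regiochemistry follows from the polarised pyranone. The two flanking oxygens emerge differentiated (silyl ether on ring B, free phenol on ring C), which is better than the chosen plan. The B1 ester allows enone 1 by aldol condensation without a vinyl ketone, also better.
- Against: A1 lacks the C1 acyl group of ring C and all carbons of both enone bridges. A Friedel–Crafts acylation at C1 (in competition with C3 between the two oxygens), an ester-to-aldehyde adjustment and two separate Claisen–Schmidt condensations would still be needed. A3 is an aromatic furan, so a reluctant 2π partner, and is moisture-sensitive.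
- Comparison: on structure, the chosen cycloaddition delivers ring C with ketone, both hydroxyls, ring B and enone 2 in one operation. On mechanism, both are polarity-matched cycloaddition and aromatisation cascades of similar plausibility. On step economy, about six to eight mostly linear steps would follow A1, against four after 12.

Alternative 2: Ring B is cut at B1–B2 and B5–B6 into the diene tert-butyl{[3-(2,4-dimethoxyphenyl)buta-1,3-dien-2-yl]oxy}dimethylsilane A5 (B2 to B5) and methyl prop-2-ynoate A6 (B6, B1). The forward Diels–Alder reaction would join the terminus next to the silyloxy carbon to the terminal alkyne carbon and the terminus next to the aryl carbon to the ester-bearing carbon. This gives the 1,4-cyclohexadiene methyl 4-(tert-butyldimethylsilyloxy)-5-(2,4-dimethoxyphenyl)cyclohexa-1,4-diene-1-carboxylate A4. A separate dehydrogenation (a quinone oxidant) would then give methyl 4-(tert-butyldimethylsilyloxy)-3-(2,4-dimethoxyphenyl)benzoate A7.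
- In favour: A6 is a far more robust dienophile than 9, and A5, a single silyl enol ether, is easier to handle than the doubly silylated ketene acetal 6. Both points are better than the chosen plan. The biaryl bond again needs no coupling, which is equal.
- Against: the two inner substituents of A5 steer in opposite senses, the silyloxy group towards A4 and the aryl group towards its regioisomer, so regiocontrol rests on the stronger donor alone. The adduct is not aromatic and the oxidation must compete with loss of the silyl enol ether. As in alternative 1, ring C arrives without its acyl group and no enone is present.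
- Comparison: on structure, it yields the same bare biaryl benzoate type as alternative 1, with no differentiation of the ring C oxygens. On mechanism, it is a plain thermal cycloaddition, simpler than the chosen cascade but without the built-in aromatisation. On step economy, it is one step longer than alternative 1 and clearly longer than the chosen plan.

Alternative 3: Both enones are traced back at once to propargylic alcohols. The precursor is the diol 3-(2,4-dimethoxyphenyl)-1-{3-[5-(3-hydroxy-3-(4-methoxyphenyl)prop-1-yn-1-yl)-2,4-dimethoxyphenyl]-4-methoxyphenyl}prop-2-yn-1-ol A9, with alkynes on rings A and C and carbinols on rings B and D. In the forward sense (Ph3P)AuNTf2 A10, a monovalent gold catalyst, in a wet alcohol solvent would trigger two Meyer–Schuster transpositions. These place the carbonyl oxygens on the alkyne carbons attached to rings A and C and form both E alkenes, giving the hexamethyl ether A8, which is the same compound as 18.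
- In favour: both enones form under neutral conditions in one step with E geometry. No vinyl ketone and no aldol step are needed, which is better than the chosen plan on enone construction. It converges on the same last intermediate, so the final deprotection is equal.
- Against: A9 needs a preformed biaryl with two different handles, so the hindered biaryl bond must be made by cross-coupling, which the chosen plan avoids. Both carbinols are benzylic to electron-rich rings and may ionise and be trapped by the solvent. Both alkynes have an ortho methoxy group, which invites gold-promoted cyclisation to benzofurans. A twofold reaction must succeed at both sites.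
- Comparison: on structure, the chosen plan builds ring C and the biaryl bond together, whereas this plan builds neither. On mechanism, both key steps are known reaction types; the gold step is milder but has more competing pathways on this substrate. On step economy, biaryl assembly plus two alkyne installations would probably make it equal to or slightly longer than the ten steps of the chosen plan.

Key step: step 6

Remark on the chemistry: mapping the diene, the ynone and the cycloaromatisation product atom by atom onto ring C shows them to be mutually consistent and to give the required 1-acyl-2,4-dioxygenated 5-aryl pattern, so no structure needs correction. Two things are changed after the key step: the two new phenols are capped before the Heck reaction, and the aryl vinyl ketone is released in the flask from a β-chloro ketone.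

Remark on the chemistry: the enol ether geometries of 5 and 6 and the configurations of racemic 8 and of 10 (a mixture of diastereomers) are erased later. 5 and 6 are written as single isomers only for definiteness.

## Route

Step 1
Reactants: 1 2-(5-bromo-2-methoxyphenyl)acetic acid; 2 2,2-dimethyl-1,3-dioxane-4,6-dione
Product: 4 methyl 4-(5-bromo-2-methoxyphenyl)-3-oxobutanoate, via acyl dioxanedione 3 (not isolated)
Conditions: DCC, DMAP, CH2Cl2, 0 °C → rt; filter, wash with aq. KHSO4, concentrate; then MeOH, reflux
Reagents that add atoms: methanol, CO
Why: Carbodiimide-mediated C-acylation of the cyclic malonate gives 3, which is opened by methanol and loses acetone and CO2 to the β-keto ester (acylation–alcoholysis of an acyl dioxanedione). The aryl bromide and the methyl ether are inert.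

Step 2
Reactants: 4 methyl 4-(5-bromo-2-methoxyphenyl)-3-oxobutanoate
Product: 5 methyl (Z)-4-(5-bromo-2-methoxyphenyl)-3-(trimethylsilyloxy)but-2-enoate
Conditions: TMSCl, Et3N, toluene, rt; filtration under argon
Reagents that add atoms: chlorotrimethylsilane, C[Si](C)(C)Cl
Why: O-Silylation of the enolised β-keto ester by soft enolisation gives the ester-conjugated silyl enol ether, the first half of the standard two-stage preparation of 1,3-bis(silyloxy)dienes.

Step 3
Reactants: 5 methyl (Z)-4-(5-bromo-2-methoxyphenyl)-3-(trimethylsilyloxy)but-2-enoate
Product: 6 (1Z,3Z)-4-(5-bromo-2-methoxyphenyl)-1-methoxy-1,3-bis(trimethylsilyloxy)buta-1,3-diene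
Conditions: LiN(i-Pr)2, THF, −78 °C; TMSCl, −78 °C → rt; hexane, filtration under argon; used crude
Reagents that add atoms: chlorotrimethylsilane, C[Si](C)(C)Cl
Why: The amide base removes the benzylic γ-proton of the vinylogous ester, and the dienolate is silylated on oxygen to the ketene acetal (γ-deprotonation and O-silylation). At −78 °C the aryl bromide is not attacked by the hindered amide.

Step 4
Reactants: 7 (E)-3-(4-methoxyphenyl)prop-2-enal
Product: 8 (E)-1-(4-methoxyphenyl)pent-1-en-4-yn-3-ol (racemic)
Conditions: HC≡CMgBr, THF, 0 °C; then sat. aq. NH4Cl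
Reagents that add atoms: ethynylmagnesium bromide, C#C[Mg]Br
Why: The hard alkynyl Grignard reagent adds 1,2 to the enal. The new carbinol centre is formed racemic and is removed by the next oxidation; the buffered quench avoids ionisation of the allylic, propargylic alcohol.

Step 5
Reactants: 8 (E)-1-(4-methoxyphenyl)pent-1-en-4-yn-3-ol
Product: 9 (E)-1-(4-methoxyphenyl)pent-1-en-4-yn-3-one
Conditions: MnO2 (activated), CH2Cl2, rt, dark; filter, use at once
Reagents that add atoms: none
Why: MnO2 oxidises allylic and propargylic alcohols selectively under neutral conditions, so the terminal alkyne and the E alkene are untouched. The cross-conjugated enynone is taken on without storage.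

Step 6
Reactants: 6 (1Z,3Z)-4-(5-bromo-2-methoxyphenyl)-1-methoxy-1,3-bis(trimethylsilyloxy)buta-1,3-diene; 9 (E)-1-(4-methoxyphenyl)pent-1-en-4-yn-3-one
Product: 12 (E)-1-[5-(5-bromo-2-methoxyphenyl)-2,4-dihydroxyphenyl]-3-(4-methoxyphenyl)prop-2-en-1-one, via cyclohexa-1,4-diene cycloadduct 10 (not isolated), via bis(trimethylsilyl) ether 11 (not isolated)
Conditions: toluene, −78 °C → rt, then 45 °C; then 1 M HCl, THF, rt
Reagents that add atoms: none
Why: This is a normal-electron-demand, strongly asynchronous (4+2) cycloaddition of a 1-alkoxy-1,3-bis(silyloxy)diene with an acetylenic ketone, the known route from such dienes and alkynones or alkynoates to acyl resorcinols. The largest HOMO coefficient of 6 lies on the aryl-bearing terminus, which bonds to the unsubstituted alkyne carbon of 9 (C5–C6), while the ketene acetal carbon bonds to the acyl-bearing alkyne carbon (C1–C2); if the process is stepwise, a Mukaiyama–Michael addition is followed by 6-exo-trig closure of the allenolate onto the oxocarbenium carbon. Ring C is thus closed as the six-membered cyclohexa-1,4-diene 10 by intermolecular cycloaddition. 10 has a doubly allylic, benzylic hydrogen in a 1,4 relation to the mixed ketal carbon, so methanol is lost readily to give the aromatic bis(silyl ether) 11, and dilute acid cleaves both aryl silyl ethers to 12. No stereocentre survives: the two sp3 centres of 10 vanish on aromatisation, and the E alkene of 9 is not touched under neutral thermal conditions. The regioselectivity needed is secured by the matching polarisation of the donor-substituted diene and the ynone. The chemoselectivity needed is secured because the terminal alkyne carbon is unhindered and strongly electrophilic, whereas the enone β-carbon is deactivated by the 4-methoxyphenyl donor and is more hindered. The (3Z) geometry of 6 places the aryl group on the outside of the s-cis diene, so the substituted terminus stays accessible.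

Step 7
Reactants: 12 (E)-1-[5-(5-bromo-2-methoxyphenyl)-2,4-dihydroxyphenyl]-3-(4-methoxyphenyl)prop-2-en-1-one
Product: 13 (E)-1-[5-(5-bromo-2-methoxyphenyl)-2,4-dimethoxyphenyl]-3-(4-methoxyphenyl)prop-2-en-1-one
Conditions: MeI (excess), K2CO3, DMF, 50 °C
Reagents that add atoms: iodomethane, CI
Why: Williamson etherification of both phenoxides; the hydrogen-bonded C2–OH needs excess reagent and gentle warming. With both phenols capped, neither phenoxide addition to the vinyl ketone nor flavanone-type closure can occur in the Heck step.

Step 8
Reactants: 14 1,3-dimethoxybenzene; 15 3-chloropropanoyl chloride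
Product: 16 3-chloro-1-(2,4-dimethoxyphenyl)propan-1-one
Conditions: AlCl3, CH2Cl2, 0 °C
Reagents that add atoms: none
Why: Friedel–Crafts acylation goes to C4 of the arene, para to one methoxy group and ortho to the other, because C2 is hindered. Keeping the mixture cold avoids cleavage of the ortho methyl ether by AlCl3.

Step 9
Reactants: 13 (E)-1-[5-(5-bromo-2-methoxyphenyl)-2,4-dimethoxyphenyl]-3-(4-methoxyphenyl)prop-2-en-1-one; 16 3-chloro-1-(2,4-dimethoxyphenyl)propan-1-one
Product: 18 (E)-1-(2,4-dimethoxyphenyl)-3-{3-[2,4-dimethoxy-5-((E)-3-(4-methoxyphenyl)prop-2-enoyl)phenyl]-4-methoxyphenyl}prop-2-en-1-one, via aryl vinyl ketone 17 (not isolated)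
Conditions: Pd(OAc)2, P(o-tol)3, Et3N, BHT (cat.), DMF, 90 °C
Reagents that add atoms: none
Why: Et3N dehydrochlorinates 16 by an E1cB pathway to the vinyl ketone 17, which undergoes a Mizoroki–Heck reaction: oxidative addition of the aryl bromide to zerovalent palladium, syn insertion and syn β-hydride elimination give the E enone. The terminal alkene of 17 reacts far faster than the internal, disubstituted enone already in 13.

Step 10
Reactants: 18 (E)-1-(2,4-dimethoxyphenyl)-3-{3-[2,4-dimethoxy-5-((E)-3-(4-methoxyphenyl)prop-2-enoyl)phenyl]-4-methoxyphenyl}prop-2-en-1-one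
Product: 19 (E)-1-(2,4-dihydroxyphenyl)-3-{3-[2,4-dihydroxy-5-((E)-3-(4-hydroxyphenyl)prop-2-enoyl)phenyl]-4-hydroxyphenyl}prop-2-en-1-one (rhuschalcone VI)
Conditions: BBr3 (excess), CH2Cl2, −78 °C → rt; then ice–water
Reagents that add atoms: none
Why: BBr3 cleaves aryl methyl ethers by boron coordination and bromide attack at methyl, a standard way from methoxychalcones to hydroxychalcones; the ethers ortho to the carbonyls go first through chelation. Excess reagent is needed because both ketones bind boron, and the cold quench limits acid-promoted closure to flavanones; both E alkenes are retained.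

## Compound list

1 | 2-(5-bromo-2-methoxyphenyl)acetic acid | COc1ccc(Br)cc1CC(=O)O | starting material
2 | 2,2-dimethyl-1,3-dioxane-4,6-dione | CC1(C)OC(=O)CC(=O)O1 | starting material
3 | 5-[2-(5-bromo-2-methoxyphenyl)-1-hydroxyethylidene]-2,2-dimethyl-1,3-dioxane-4,6-dione | COc1ccc(Br)cc1CC(O)=C1C(=O)OC(C)(C)OC1=O | intermediate
4 | methyl 4-(5-bromo-2-methoxyphenyl)-3-oxobutanoate | COC(=O)CC(=O)Cc1cc(Br)ccc1OC | intermediate
5 | methyl (Z)-4-(5-bromo-2-methoxyphenyl)-3-(trimethylsilyloxy)but-2-enoate | COC(=O)/C=C(/Cc1cc(Br)ccc1OC)O[Si](C)(C)C | intermediate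
6 | (1Z,3Z)-4-(5-bromo-2-methoxyphenyl)-1-methoxy-1,3-bis(trimethylsilyloxy)buta-1,3-diene | CO/C(O[Si](C)(C)C)=C/C(O[Si](C)(C)C)=C/c1cc(Br)ccc1OC | intermediate
7 | (E)-3-(4-methoxyphenyl)prop-2-enal | COc1ccc(/C=C/C=O)cc1 | starting material
8 | (E)-1-(4-methoxyphenyl)pent-1-en-4-yn-3-ol, racemic | COc1ccc(/C=C/C(O)C#C)cc1 | intermediate
9 | (E)-1-(4-methoxyphenyl)pent-1-en-4-yn-3-one | COc1ccc(/C=C/C(=O)C#C)cc1 | intermediate
10 | (E)-1-[3-(5-bromo-2-methoxyphenyl)-6-methoxy-4,6-bis(trimethylsilyloxy)cyclohexa-1,4-dien-1-yl]-3-(4-methoxyphenyl)prop-2-en-1-one, mixture of diastereomers | COc1ccc(/C=C/C(=O)C2=CC(c3cc(Br)ccc3OC)C(O[Si](C)(C)C)=CC2(OC)O[Si](C)(C)C)cc1 | intermediate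
11 | (E)-1-[5-(5-bromo-2-methoxyphenyl)-2,4-bis(trimethylsilyloxy)phenyl]-3-(4-methoxyphenyl)prop-2-en-1-one | COc1ccc(/C=C/C(=O)c2cc(-c3cc(Br)ccc3OC)c(O[Si](C)(C)C)cc2O[Si](C)(C)C)cc1 | intermediate
12 | (E)-1-[5-(5-bromo-2-methoxyphenyl)-2,4-dihydroxyphenyl]-3-(4-methoxyphenyl)prop-2-en-1-one | COc1ccc(/C=C/C(=O)c2cc(-c3cc(Br)ccc3OC)c(O)cc2O)cc1 | intermediate
13 | (E)-1-[5-(5-bromo-2-methoxyphenyl)-2,4-dimethoxyphenyl]-3-(4-methoxyphenyl)prop-2-en-1-one | COc1ccc(/C=C/C(=O)c2cc(-c3cc(Br)ccc3OC)c(OC)cc2OC)cc1 | intermediate
14 | 1,3-dimethoxybenzene | COc1cccc(OC)c1 | starting material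
15 | 3-chloropropanoyl chloride | O=C(Cl)CCCl | starting material
16 | 3-chloro-1-(2,4-dimethoxyphenyl)propan-1-one | COc1ccc(C(=O)CCCl)c(OC)c1 | intermediate
17 | 1-(2,4-dimethoxyphenyl)prop-2-en-1-one | COc1ccc(C(=O)C=C)c(OC)c1 | intermediate
18 | (E)-1-(2,4-dimethoxyphenyl)-3-{3-[2,4-dimethoxy-5-((E)-3-(4-methoxyphenyl)prop-2-enoyl)phenyl]-4-methoxyphenyl}prop-2-en-1-one | COc1ccc(/C=C/C(=O)c2cc(-c3cc(/C=C/C(=O)c4ccc(OC)cc4OC)ccc3OC)c(OC)cc2OC)cc1 | intermediate
19 | (E)-1-(2,4-dihydroxyphenyl)-3-{3-[2,4-dihydroxy-5-((E)-3-(4-hydroxyphenyl)prop-2-enoyl)phenyl]-4-hydroxyphenyl}prop-2-en-1-one (rhuschalcone VI) | Oc1ccc(/C=C/C(=O)c2cc(-c3cc(/C=C/C(=O)c4ccc(O)cc4O)ccc3O)c(O)cc2O)cc1 | target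

## Step count and least certain steps

Total step count: 10. Longest linear sequence: 7 steps (steps 1, 2, 3, 6, 7, 9 and 10).

**Step 6 (key step).** Bond formation at the aryl-substituted diene terminus, which has an ortho methoxy group nearby, may be slow. Hydrolytic decay of the diene and oligomerisation of the terminal ynone could then outpace the cycloaddition, and conjugate addition at the styryl enone could compete. The fallback sets out from 6 and returns at 13. 6 would be heated with an excess of but-3-yn-2-one, a small and robust ynone with no second acceptor site, and hydrolysed as in step 6 to give 1-[5-(5-bromo-2-methoxyphenyl)-2,4-dihydroxyphenyl]ethan-1-one F1. Methylation (MeI, K2CO3, DMF) would give 1-[5-(5-bromo-2-methoxyphenyl)-2,4-dimethoxyphenyl]ethan-1-one F2. A Claisen–Schmidt condensation of F2 with 4-methoxybenzaldehyde (KOH, EtOH) would then build enone 2 after the ring and deliver 13.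

**Step 9.** The vinyl ketone released in the flask may be consumed by radical polymerisation or by amine- or phosphine-initiated oligomerisation faster than the electron-rich aryl bromide adds to zerovalent palladium. The fallback sets out from 13 and returns at 18 without any vinyl ketone. Palladium-catalysed formylation of 13 (Pd(OAc)2, di(1-adamantyl)-n-butylphosphine, CO/H2, TMEDA, toluene, 100 °C) would give 3-{2,4-dimethoxy-5-[(E)-3-(4-methoxyphenyl)prop-2-enoyl]phenyl}-4-methoxybenzaldehyde F3. A Claisen–Schmidt condensation of F3 with commercial 1-(2,4-dimethoxyphenyl)ethanone (KOH, EtOH, rt) would give 18.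

**Step 10.** Six ether cleavages on one molecule may stop at mixtures of partly methylated products. The acid released may also drive oxa-Michael closure of the freed 2-hydroxyaryl enones to flavanones or add HBr across the enones. The fallback sets out from 12 and returns at 19, moving the boron chemistry to a simpler stage and ending with a mild acid deprotection. It runs as follows:
- BBr3 on 12, where only two ethers and one enone are present, would give (E)-1-[5-(5-bromo-2-hydroxyphenyl)-2,4-dihydroxyphenyl]-3-(4-hydroxyphenyl)prop-2-en-1-one F4.
- NaH and MOMCl in DMF would convert F4 into (E)-1-{5-[5-bromo-2-(methoxymethoxy)phenyl]-2,4-bis(methoxymethoxy)phenyl}-3-[4-(methoxymethoxy)phenyl]prop-2-en-1-one F5.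
- The ring A partner would come from commercial 2,4-dihydroxybenzaldehyde: protection gives 2,4-bis(methoxymethoxy)benzaldehyde F6; CH2=CHMgBr gives 1-[2,4-bis(methoxymethoxy)phenyl]prop-2-en-1-ol F7; MnO2 gives 1-[2,4-bis(methoxymethoxy)phenyl]prop-2-en-1-one F8.
- A Heck reaction of F5 with F8 (Pd(OAc)2, P(o-tol)3, Et3N, DMF) would give (E)-1-[2,4-bis(methoxymethoxy)phenyl]-3-{3-[2,4-bis(methoxymethoxy)-5-((E)-3-(4-(methoxymethoxy)phenyl)prop-2-enoyl)phenyl]-4-(methoxymethoxy)phenyl}prop-2-en-1-one F9.
- HCl in MeOH at 50 °C would remove all six acetals from F9 and give 19.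

**Step 5.** The terminal enynone may polymerise or undergo Michael addition during long contact with the oxidant, on concentration or on standing, and the alcohol 8 may ionise on acidic surfaces. The fallback sets out from 7 and returns at 9, keeping the alkyne capped until just before use. Addition of LiC≡CSiMe3 to 7 (THF, −78 °C) would give (E)-1-(4-methoxyphenyl)-5-(trimethylsilyl)pent-1-en-4-yn-3-ol F10. MnO2 would oxidise F10 to the storable (E)-1-(4-methoxyphenyl)-5-(trimethylsilyl)pent-1-en-4-yn-3-one F11. Protodesilylation of F11 with dilute Na2B4O7 in aqueous MeOH, immediately before the cycloaddition, would release 9.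

## Further compounds

F1 | step 6 | 1-[5-(5-bromo-2-methoxyphenyl)-2,4-dihydroxyphenyl]ethan-1-one | CC(=O)c1cc(-c2cc(Br)ccc2OC)c(O)cc1O
F2 | step 6 | 1-[5-(5-bromo-2-methoxyphenyl)-2,4-dimethoxyphenyl]ethan-1-one | CC(=O)c1cc(-c2cc(Br)ccc2OC)c(OC)cc1OC
F3 | step 9 | 3-{2,4-dimethoxy-5-[(E)-3-(4-methoxyphenyl)prop-2-enoyl]phenyl}-4-methoxybenzaldehyde | COc1ccc(/C=C/C(=O)c2cc(-c3cc(C=O)ccc3OC)c(OC)cc2OC)cc1
F4 | step 10 | (E)-1-[5-(5-bromo-2-hydroxyphenyl)-2,4-dihydroxyphenyl]-3-(4-hydroxyphenyl)prop-2-en-1-one | Oc1ccc(/C=C/C(=O)c2cc(-c3cc(Br)ccc3O)c(O)cc2O)cc1
F5 | step 10 | (E)-1-{5-[5-bromo-2-(methoxymethoxy)phenyl]-2,4-bis(methoxymethoxy)phenyl}-3-[4-(methoxymethoxy)phenyl]prop-2-en-1-one | COCOc1ccc(/C=C/C(=O)c2cc(-c3cc(Br)ccc3OCOC)c(OCOC)cc2OCOC)cc1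
F6 | step 10 | 2,4-bis(methoxymethoxy)benzaldehyde | COCOc1ccc(C=O)c(OCOC)c1
F7 | step 10 | 1-[2,4-bis(methoxymethoxy)phenyl]prop-2-en-1-ol | COCOc1ccc(C(O)C=C)c(OCOC)c1
F8 | step 10 | 1-[2,4-bis(methoxymethoxy)phenyl]prop-2-en-1-one | COCOc1ccc(C(=O)C=C)c(OCOC)c1
F9 | step 10 | (E)-1-[2,4-bis(methoxymethoxy)phenyl]-3-{3-[2,4-bis(methoxymethoxy)-5-((E)-3-(4-(methoxymethoxy)phenyl)prop-2-enoyl)phenyl]-4-(methoxymethoxy)phenyl}prop-2-en-1-one | COCOc1ccc(/C=C/C(=O)c2cc(-c3cc(/C=C/C(=O)c4ccc(OCOC)cc4OCOC)ccc3OCOC)c(OCOC)cc2OCOC)cc1
F10 | step 5 | (E)-1-(4-methoxyphenyl)-5-(trimethylsilyl)pent-1-en-4-yn-3-ol | COc1ccc(/C=C/C(O)C#C[Si](C)(C)C)cc1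
F11 | step 5 | (E)-1-(4-methoxyphenyl)-5-(trimethylsilyl)pent-1-en-4-yn-3-one | COc1ccc(/C=C/C(=O)C#C[Si](C)(C)C)cc1
A1 | alternative 1 | methyl 4-(tert-butyldimethylsilyloxy)-3-(2-hydroxy-4-methoxyphenyl)benzoate | COC(=O)c1ccc(O[Si](C)(C)C(C)(C)C)c(-c2ccc(OC)cc2O)c1
A2 | alternative 1 | methyl 2-oxo-2H-pyran-5-carboxylate (methyl coumalate) | COC(=O)C1=COC(=O)C=C1
A3 | alternative 1 | tert-butyl[(6-methoxy-1-benzofuran-2-yl)oxy]dimethylsilane | COc1ccc2cc(O[Si](C)(C)C(C)(C)C)oc2c1
A4 | alternative 2 | methyl 4-(tert-butyldimethylsilyloxy)-5-(2,4-dimethoxyphenyl)cyclohexa-1,4-diene-1-carboxylate | COC(=O)C1=CCC(O[Si](C)(C)C(C)(C)C)=C(c2ccc(OC)cc2OC)C1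
A5 | alternative 2 | tert-butyl{[3-(2,4-dimethoxyphenyl)buta-1,3-dien-2-yl]oxy}dimethylsilane | C=C(O[Si](C)(C)C(C)(C)C)C(=C)c1ccc(OC)cc1OC
A6 | alternative 2 | methyl prop-2-ynoate | C#CC(=O)OC
A7 | alternative 2 | methyl 4-(tert-butyldimethylsilyloxy)-3-(2,4-dimethoxyphenyl)benzoate | COC(=O)c1ccc(O[Si](C)(C)C(C)(C)C)c(-c2ccc(OC)cc2OC)c1
A8 | alternative 3 | (E)-1-(2,4-dimethoxyphenyl)-3-{3-[2,4-dimethoxy-5-((E)-3-(4-methoxyphenyl)prop-2-enoyl)phenyl]-4-methoxyphenyl}prop-2-en-1-one (identical with 18) | COc1ccc(/C=C/C(=O)c2cc(-c3cc(/C=C/C(=O)c4ccc(OC)cc4OC)ccc3OC)c(OC)cc2OC)cc1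
A9 | alternative 3 | 3-(2,4-dimethoxyphenyl)-1-{3-[5-(3-hydroxy-3-(4-methoxyphenyl)prop-1-yn-1-yl)-2,4-dimethoxyphenyl]-4-methoxyphenyl}prop-2-yn-1-ol | COc1ccc(C(O)C#Cc2cc(-c3cc(C(O)C#Cc4ccc(OC)cc4OC)ccc3OC)c(OC)cc2OC)cc1
A10 | alternative 3 | (triphenylphosphine)gold bis(trifluoromethanesulfonyl)imide, (Ph3P)AuNTf2 | FC(F)(F)S(=O)(=O)N([Au-][P+](c1ccccc1)(c1ccccc1)c1ccccc1)S(=O)(=O)C(F)(F)F
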